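**Retrosynthetic overview**
1. The strategy rests on ring A (C1 OMe, C2 H, C3 OH, C4 and C6 4-hydroxybenzyl, C5 CH2CH2–ring B). It is a polyketide-type resorcinol whose C6–C1–C2–C3–C4 carbons and two benzylic CH2 groups map onto C1–C7 of a symmetrical 1,7-diarylheptane-3,5-dione, and whose C5 and ethylene bridge map onto a ring-B dihydrocinnamoyl unit.
2. Target 16 ⇐ hydrogenolysis of four benzyl ethers ⇐ mono-O-methylation of the symmetrical resorcinol 14, whose C1 and C3 hydroxyls are equivalent, so only one monomethyl ether exists.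
3. Ring A, the only ring made, ⇐ base-induced aldol condensation and aromatisation of the 4-benzylated nonane-3,5,7-trione 12, forming the ring A C5–C6 bond.
4. 12 ⇐ γ-acylation of the dianion of dione 4 with the ring-B Weinreb amide 11.
5. 4 ⇐ pentane-2,4-dione and two molecules of chloride 2; 11 ⇐ 3-bromo-5-hydroxybenzaldehyde by benzylation, Horner–Wadsworth–Emmons olefination, Negishi benzylation and alkene hydrogenation.

Key step: step 7

Remark on the chemistry: the target has no stereocentre; triketone 12 is racemic at C4, is handled as a mixture of keto and enol tautomers, and its chain is numbered from C1 (the CH2 on ring B) to C9 (the CH2 on the 4-benzyloxyphenyl ring), with carbonyls at C3, C5 and C7.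

**Step 1**
Reactants: 1 pentane-2,4-dione; 2 1-(benzyloxy)-4-(chloromethyl)benzene (2 equiv in two portions)
Product: 4 1,7-bis[4-(benzyloxy)phenyl]heptane-3,5-dione, via monobenzylated hexanedione 3 (not isolated)
Conditions: LiN(i-Pr)2 (2.1 equiv), THF, −78 to 0 °C; 2 (1.0 equiv), 0 °C; LiN(i-Pr)2 (1.1 equiv), −78 to 0 °C; 2 (1.0 equiv), 0 °C; aq. NH4Cl
Reagents that add atoms: none
Why: Hauser–Harris γ-alkylation of a β-diketone 1,3-dianion run twice in one flask; the terminal carbanion is far more nucleophilic than the central enolate carbon, and the second deprotonation of the enolate of 3 should occur at the methyl rather than the methylene terminus (kinetic order CH3 > CH2), which places the second benzyl group at the other end.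

**Step 2**
Reactants: 5 3-bromo-5-hydroxybenzaldehyde
Product: 6 3-(benzyloxy)-5-bromobenzaldehyde
Conditions: BnBr, K2CO3, DMF, 25 °C
Reagents that add atoms: benzyl bromide, BrCc1ccccc1
Why: Williamson etherification of the phenoxide with a reactive benzylic halide; the aldehyde has no α-hydrogen and the aryl bromide is inert.

**Step 3**
Reactants: 6 3-(benzyloxy)-5-bromobenzaldehyde; 7 diethyl {2-[methoxy(methyl)amino]-2-oxoethyl}phosphonate
Product: 8 (E)-3-[3-(benzyloxy)-5-bromophenyl]-N-methoxy-N-methylprop-2-enamide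
Conditions: NaH, THF, 0 to 25 °C
Reagents that add atoms: none
Why: Horner–Wadsworth–Emmons olefination with a stabilised phosphonate anion should give the E-enamide and installs the Weinreb amide together with the two bridge carbons; the alkene geometry is lost in step 5.

**Step 4**
Reactants: 8 (E)-3-[3-(benzyloxy)-5-bromophenyl]-N-methoxy-N-methylprop-2-enamide; 2 1-(benzyloxy)-4-(chloromethyl)benzene
Product: 10 (E)-3-{3-(benzyloxy)-5-[4-(benzyloxy)benzyl]phenyl}-N-methoxy-N-methylprop-2-enamide, via benzylzinc chloride 9 (not isolated)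
Conditions: 2, Zn dust, LiCl, THF, 25 °C; then 8, Pd(OAc)2 (2 mol%), SPhos (4 mol%), THF, 25 to 40 °C
Reagents that add atoms: none
Why: Negishi coupling; zinc inserts into the benzylic chloride in the presence of LiCl, the aryl bromide adds oxidatively to zerovalent palladium, and the benzylzinc reagent transmetalates without attacking the enamide or the Weinreb amide.

**Step 5**
Reactants: 10 (E)-3-{3-(benzyloxy)-5-[4-(benzyloxy)benzyl]phenyl}-N-methoxy-N-methylprop-2-enamide
Product: 11 3-{3-(benzyloxy)-5-[4-(benzyloxy)benzyl]phenyl}-N-methoxy-N-methylpropanamide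
Conditions: H2 (3 atm), RhCl(PPh3)3 (5 mol%), toluene–EtOH (1:1), 40 °C
Reagents that add atoms: none
Why: Homogeneous hydrogenation with RhCl(PPh3)3 should saturate the disubstituted conjugated alkene without hydrogenolysis of the aryl benzyl ethers, the diarylmethane CH2 or the N–O bond.

**Step 6**
Reactants: 4 1,7-bis[4-(benzyloxy)phenyl]heptane-3,5-dione (1.3 equiv); 11 3-{3-(benzyloxy)-5-[4-(benzyloxy)benzyl]phenyl}-N-methoxy-N-methylpropanamide
Product: 12 4-[4-(benzyloxy)benzyl]-1-{3-(benzyloxy)-5-[4-(benzyloxy)benzyl]phenyl}-9-[4-(benzyloxy)phenyl]nonane-3,5,7-trione (racemic at C4, tautomeric mixture)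
Conditions: 4, LiN(i-Pr)2 (2.1 equiv per 4), THF, −78 to 0 °C; 11, −78 to −30 °C; AcOH, −78 °C; neutral work-up, crude 12 used at once
Reagents that add atoms: none
Why: γ-Acylation of a β-diketone 1,3-dianion (Hauser–Harris) with a Weinreb amide; the two termini of 4 are identical, the terminal carbanion adds to the amide, and the chelated tetrahedral intermediate keeps the new C3 carbonyl masked until the acidic quench, so neither over-addition nor premature cyclisation should occur, and the new C4 centre forms racemic and is later erased.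

**Step 7**
Reactants: 12 4-[4-(benzyloxy)benzyl]-1-{3-(benzyloxy)-5-[4-(benzyloxy)benzyl]phenyl}-9-[4-(benzyloxy)phenyl]nonane-3,5,7-trione
Product: 14 4,6-bis[4-(benzyloxy)benzyl]-5-(2-{3-(benzyloxy)-5-[4-(benzyloxy)benzyl]phenyl}ethyl)benzene-1,3-diol, via cyclic aldol adduct 13 (not isolated)
Conditions: KOH (0.5 M aq., 1.5 equiv), MeOH–THF (1:1), argon, 0 to 25 °C; then 1 M HCl to pH 3
Reagents that add atoms: none
Why: Hydroxide first removes C6–H of the unsubstituted C5–C7 1,3-diketone, so this unit is held as an enolate while the C3 carbonyl next to the benzylated C4 stays ketonic, and reversible γ-deprotonation at C8 gives a dienolate whose terminal carbon adds to C3 in an intramolecular aldol reaction to give 13. E1cB loss of water from 13 across C3–C4 and tautomerisation of the cyclohexenedione give the aromatic ring A and make the sequence irreversible. The closest known reaction is the base-induced aldol cyclisation of 2,4,6-triketones to resorcinols, as in heptane-2,4,6-trione to orcinol. Ring A closes in a 6-(enolendo)-exo-trig mode by forming the bond between chain C8 and C3, which are ring A C6 and C5. No stereocentre remains, since the three sp3 ring centres of 13 all become aromatic carbons. The step needs closure of C8 onto C3 and not of C2 onto the C7 carbonyl, which the preferred enolate formation in the less substituted diketone should secure because C7 is then deactivated as part of the enolate, and it needs C- rather than O-cyclisation, which the basic medium secures because the 4-pyranone forms only under acid.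

**Step 8**
Reactants: 14 4,6-bis[4-(benzyloxy)benzyl]-5-(2-{3-(benzyloxy)-5-[4-(benzyloxy)benzyl]phenyl}ethyl)benzene-1,3-diol
Product: 15 2,4-bis[4-(benzyloxy)benzyl]-3-(2-{3-(benzyloxy)-5-[4-(benzyloxy)benzyl]phenyl}ethyl)-5-methoxyphenol
Conditions: MeI (1.0 equiv), K2CO3 (1.0 equiv), acetone, 25 °C; unreacted 14 recovered and recycled
Reagents that add atoms: iodomethane, CI
Why: Williamson O-methylation with a limiting amount of MeI; the two hydroxyls of 14 are equivalent about the C2···C5 axis of ring A, so the monoether is a single compound, expected in a statistical distribution beside recovered 14 and the separable dimethyl ether.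

**Step 9**
Reactants: 15 2,4-bis[4-(benzyloxy)benzyl]-3-(2-{3-(benzyloxy)-5-[4-(benzyloxy)benzyl]phenyl}ethyl)-5-methoxyphenol
Product: 16 3-(2-{3-hydroxy-5-[(4-hydroxyphenyl)methyl]phenyl}ethyl)-2,4-bis[(4-hydroxyphenyl)methyl]-5-methoxyphenol (target)
Conditions: H2 (1 atm), 10% Pd/C, EtOAc–MeOH, 25 °C
Reagents that add atoms: none
Why: Catalytic hydrogenolysis of the four aryl benzyl ethers over Pd/C; the aryl methyl ether, the diarylmethane CH2 groups and the bibenzyl bridge are inert under these conditions.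

**Compound list**
1 | pentane-2,4-dione | CC(=O)CC(C)=O | starting material
2 | 1-(benzyloxy)-4-(chloromethyl)benzene | ClCc1ccc(OCc2ccccc2)cc1 | starting material
3 | 6-[4-(benzyloxy)phenyl]hexane-2,4-dione | CC(=O)CC(=O)CCc1ccc(OCc2ccccc2)cc1 | intermediate (not isolated)
4 | 1,7-bis[4-(benzyloxy)phenyl]heptane-3,5-dione | O=C(CCc1ccc(OCc2ccccc2)cc1)CC(=O)CCc1ccc(OCc2ccccc2)cc1 | intermediate
5 | 3-bromo-5-hydroxybenzaldehyde | O=Cc1cc(O)cc(Br)c1 | starting material
6 | 3-(benzyloxy)-5-bromobenzaldehyde | O=Cc1cc(OCc2ccccc2)cc(Br)c1 | intermediate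
7 | diethyl {2-[methoxy(methyl)amino]-2-oxoethyl}phosphonate | CCOP(=O)(CC(=O)N(C)OC)OCC | starting material
8 | (E)-3-[3-(benzyloxy)-5-bromophenyl]-N-methoxy-N-methylprop-2-enamide | CON(C)C(=O)/C=C/c1cc(OCc2ccccc2)cc(Br)c1 | intermediate
9 | [4-(benzyloxy)benzyl]zinc chloride | Cl[Zn]Cc1ccc(OCc2ccccc2)cc1 | intermediate (not isolated)
10 | (E)-3-{3-(benzyloxy)-5-[4-(benzyloxy)benzyl]phenyl}-N-methoxy-N-methylprop-2-enamide | CON(C)C(=O)/C=C/c1cc(OCc2ccccc2)cc(Cc2ccc(OCc3ccccc3)cc2)c1 | intermediate
11 | 3-{3-(benzyloxy)-5-[4-(benzyloxy)benzyl]phenyl}-N-methoxy-N-methylpropanamide | CON(C)C(=O)CCc1cc(OCc2ccccc2)cc(Cc2ccc(OCc3ccccc3)cc2)c1 | intermediate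
12 | 4-[4-(benzyloxy)benzyl]-1-{3-(benzyloxy)-5-[4-(benzyloxy)benzyl]phenyl}-9-[4-(benzyloxy)phenyl]nonane-3,5,7-trione (racemic) | O=C(CCc1cc(OCc2ccccc2)cc(Cc2ccc(OCc3ccccc3)cc2)c1)C(Cc1ccc(OCc2ccccc2)cc1)C(=O)CC(=O)CCc1ccc(OCc2ccccc2)cc1 | intermediate
13 | 4,6-bis[4-(benzyloxy)benzyl]-5-(2-{3-(benzyloxy)-5-[4-(benzyloxy)benzyl]phenyl}ethyl)-5-hydroxycyclohexane-1,3-dione (mixture of diastereomers) | OC1(CCc2cc(OCc3ccccc3)cc(Cc3ccc(OCc4ccccc4)cc3)c2)C(Cc2ccc(OCc3ccccc3)cc2)C(=O)CC(=O)C1Cc1ccc(OCc2ccccc2)cc1 | intermediate (not isolated)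
14 | 4,6-bis[4-(benzyloxy)benzyl]-5-(2-{3-(benzyloxy)-5-[4-(benzyloxy)benzyl]phenyl}ethyl)benzene-1,3-diol | Oc1cc(O)c(Cc2ccc(OCc3ccccc3)cc2)c(CCc2cc(OCc3ccccc3)cc(Cc3ccc(OCc4ccccc4)cc3)c2)c1Cc1ccc(OCc2ccccc2)cc1 | intermediate
15 | 2,4-bis[4-(benzyloxy)benzyl]-3-(2-{3-(benzyloxy)-5-[4-(benzyloxy)benzyl]phenyl}ethyl)-5-methoxyphenol | COc1cc(O)c(Cc2ccc(OCc3ccccc3)cc2)c(CCc2cc(OCc3ccccc3)cc(Cc3ccc(OCc4ccccc4)cc3)c2)c1Cc1ccc(OCc2ccccc2)cc1 | intermediate
16 | 3-(2-{3-hydroxy-5-[(4-hydroxyphenyl)methyl]phenyl}ethyl)-2,4-bis[(4-hydroxyphenyl)methyl]-5-methoxyphenol | COc1cc(O)c(Cc2ccc(O)cc2)c(CCc2cc(O)cc(Cc3ccc(O)cc3)c2)c1Cc1ccc(O)cc1 | target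

**Step count and risks**
Total: 9 steps. Longest linear sequence: 8 steps (steps 2 to 9, from 5 to 16).

Step 7 is the most likely to fail. The ring may close through the other enolate (the bridge α-carbon C2 onto the C7 carbonyl) to give the constitutional isomer. Hydroxide may also fragment the 2-benzylated diketone by retro-Claisen cleavage, and unclosed material may cyclise through oxygen on acidification. The fallback builds the substitution of ring A on a preformed resorcinol ring by halogenation and cross-coupling, so no regiochemical choice arises at ring closure. It sets out from 6, uses 9 made from 2 as in step 4, and comes back to the route at 16. Olefination of 6 with the anion of diethyl (3,5-dimethoxybenzyl)phosphonate (NaH, THF; Horner–Wadsworth–Emmons) should give the stilbene (E)-1-(benzyloxy)-3-bromo-5-[2-(3,5-dimethoxyphenyl)ethenyl]benzene F1. Diimide reduction (p-toluenesulfonyl hydrazide, NaOAc, THF–H2O, reflux) should give the bibenzyl 1-(benzyloxy)-3-bromo-5-[2-(3,5-dimethoxyphenyl)ethyl]benzene F2. N-Bromosuccinimide (2 equiv, MeCN, 0 °C) should brominate the dimethoxy ring at its two positions next to the chain, each ortho to one methoxy group and para to the other, to give the tribromide 1-(benzyloxy)-3-bromo-5-[2-(2,6-dibromo-3,5-dimethoxyphenyl)ethyl]benzene F3. Threefold Negishi coupling with 9 (Pd(OAc)2, SPhos, THF, 50 °C) should give the dimethyl ether 2,4-bis[4-(benzyloxy)benzyl]-3-(2-{3-(benzyloxy)-5-[4-(benzyloxy)benzyl]phenyl}ethyl)-1,5-dimethoxybenzene F4. Hydrogenolysis (H2, Pd/C) should give the triphenol 3-{2-[3-hydroxy-5-(4-hydroxybenzyl)phenyl]ethyl}-2,4-bis(4-hydroxybenzyl)-1,5-dimethoxybenzene F5. NaSEt (excess, DMF, 120 °C) should then remove one of the two equivalent methyl groups, the phenoxide so formed protecting the second, to give 16.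

Step 6 is the second risk. The hindered secondary carbanion may add slowly and be quenched by proton transfer, or the tetrahedral intermediate may collapse early and the freed triketone cyclise without control. The fallback replaces acylation by aldol addition and oxidation; it sets out from 11 and 4 and comes back at 12. Reduction of 11 with i-Bu2AlH (THF, −78 °C) should give the aldehyde 3-{3-(benzyloxy)-5-[4-(benzyloxy)benzyl]phenyl}propanal F6. Addition of the dianion of 4 (LiN(i-Pr)2, THF, −78 °C) should give the hydroxy diketone 4-[4-(benzyloxy)benzyl]-1-{3-(benzyloxy)-5-[4-(benzyloxy)benzyl]phenyl}-9-[4-(benzyloxy)phenyl]-3-hydroxynonane-5,7-dione F7 as a mixture of diastereomers. Oxidation with Dess–Martin periodinane (NaHCO3, CH2Cl2, 0 °C) should give 12.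

Step 1 is the third risk. The second deprotonation may occur at the methylene instead of the methyl terminus of 3, or proton exchange between the anions may lead to a mixture of polyalkylated diones. The fallback introduces the second arm by aldol condensation and hydrogenation; it sets out from 3, isolated after the first alkylation, and comes back at 4. Boron-templated condensation of 3 with 4-(benzyloxy)benzaldehyde at the methyl group (B2O3, B(On-Bu)3, n-BuNH2, EtOAc, 70 °C; then dilute HCl) should give the enone (E)-1,7-bis[4-(benzyloxy)phenyl]hept-1-ene-3,5-dione F8. Hydrogenation over RhCl(PPh3)3 as in step 5 should give 4.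

**Further compounds**
F1 | step 7 | (E)-1-(benzyloxy)-3-bromo-5-[2-(3,5-dimethoxyphenyl)ethenyl]benzene | COc1cc(OC)cc(/C=C/c2cc(OCc3ccccc3)cc(Br)c2)c1
F2 | step 7 | 1-(benzyloxy)-3-bromo-5-[2-(3,5-dimethoxyphenyl)ethyl]benzene | COc1cc(OC)cc(CCc2cc(OCc3ccccc3)cc(Br)c2)c1
F3 | step 7 | 1-(benzyloxy)-3-bromo-5-[2-(2,6-dibromo-3,5-dimethoxyphenyl)ethyl]benzene | COc1cc(OC)c(Br)c(CCc2cc(OCc3ccccc3)cc(Br)c2)c1Br
F4 | step 7 | 2,4-bis[4-(benzyloxy)benzyl]-3-(2-{3-(benzyloxy)-5-[4-(benzyloxy)benzyl]phenyl}ethyl)-1,5-dimethoxybenzene | COc1cc(OC)c(Cc2ccc(OCc3ccccc3)cc2)c(CCc2cc(OCc3ccccc3)cc(Cc3ccc(OCc4ccccc4)cc3)c2)c1Cc1ccc(OCc2ccccc2)cc1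
F5 | step 7 | 3-{2-[3-hydroxy-5-(4-hydroxybenzyl)phenyl]ethyl}-2,4-bis(4-hydroxybenzyl)-1,5-dimethoxybenzene | COc1cc(OC)c(Cc2ccc(O)cc2)c(CCc2cc(O)cc(Cc3ccc(O)cc3)c2)c1Cc1ccc(O)cc1
F6 | step 6 | 3-{3-(benzyloxy)-5-[4-(benzyloxy)benzyl]phenyl}propanal | O=CCCc1cc(OCc2ccccc2)cc(Cc2ccc(OCc3ccccc3)cc2)c1
F7 | step 6 | 4-[4-(benzyloxy)benzyl]-1-{3-(benzyloxy)-5-[4-(benzyloxy)benzyl]phenyl}-9-[4-(benzyloxy)phenyl]-3-hydroxynonane-5,7-dione (mixture of diastereomers) | OC(CCc1cc(OCc2ccccc2)cc(Cc2ccc(OCc3ccccc3)cc2)c1)C(Cc1ccc(OCc2ccccc2)cc1)C(=O)CC(=O)CCc1ccc(OCc2ccccc2)cc1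
F8 | step 1 | (E)-1,7-bis[4-(benzyloxy)phenyl]hept-1-ene-3,5-dione | O=C(/C=C/c1ccc(OCc2ccccc2)cc1)CC(=O)CCc1ccc(OCc2ccccc2)cc1
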